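The target is a single 25-membered lactone ring (ring oxygen plus C1 to C24) with no functionality besides the ester. The key step exploits that C8 and C9 are neighbouring, unfunctionalised ring methylenes, so their bond can be traced back to an alkene and further to two aldehyde carbons. 8-Hydroxyoctanoic acid (1) and 16-bromohexadecan-1-ol (2) are joined through the ester oxygen and oxidised to open-chain dialdehyde 7, whose formyl carbons are C8 and C9. One low-valent titanium coupling then forms the C8–C9 bond and closes the ring as alkene 9; hydrogenation to lactone 10 erases the alkene geometry.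

Key step: step 3

Remarks on the chemistry:
- Numbering follows the lactone: C1 is the carbonyl carbon and C24 the carbon on the ring oxygen.
- Carbon count: the acid arm must hold eight carbons with the formyl carbon as C8, so this aldehyde is taken from the primary alcohol of an eight-carbon ω-hydroxy acid. A terminal alkene used as aldehyde surrogate would need nine carbons, because ozonolysis removes the terminal carbon; an eight-carbon alkenoic acid would give a ring one carbon too small.
- Assumption: the titanium coupling should give mainly the E alkene, so 9 is written as E; any Z isomer would converge on 10 in step 4.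
- Assumption: 1 and 2 are taken as catalogue compounds.

Step 1
Reactants: 1 8-hydroxyoctanoic acid; 2 16-bromohexadecan-1-ol
Product: 4 16-hydroxyhexadecyl 8-hydroxyoctanoate, via cesium 8-hydroxyoctanoate 3 (not isolated)
Conditions: Cs2CO3 (0.5 equiv), DMF, rt; then 2, 50 °C
Reagents that add atoms: none
Why: Carboxylate O-alkylation (SN2): the cesium carboxylate 3, weakly ion-paired in DMF, displaces the primary bromide of 2, while the primary hydroxyl groups are not deprotonated in this near-neutral medium and stay free; no stereocentre is formed.

Step 2
Reactants: 4 16-hydroxyhexadecyl 8-hydroxyoctanoate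
Product: 7 16-oxohexadecyl 8-oxooctanoate, via 16-hydroxyhexadecyl 8-oxooctanoate 5 (not isolated), via 16-oxohexadecyl 8-hydroxyoctanoate 6 (not isolated)
Conditions: Dess–Martin periodinane (2.4 equiv), CH2Cl2, 0 °C to rt
Reagents that add atoms: none
Why: Dess–Martin oxidation: each primary alcohol exchanges onto the hypervalent iodine centre and is oxidised to the aldehyde without over-oxidation in anhydrous CH2Cl2, the ester being inert, so both chain ends reach the aldehyde level in one flask; no stereocentre is formed.

Step 3
Reactants: 7 16-oxohexadecyl 8-oxooctanoate
Product: 9 (E)-tetracos-8-en-24-olide, via titanium pinacolate 8 (not isolated)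
Conditions: TiCl3(DME)1.5, Zn–Cu couple, DME, reflux; then 7 in DME by syringe pump (about 30 h, about 1 mM final concentration), reflux
Reagents that add atoms: none
Why: McMurry carbonyl coupling: electron transfer from the low-valent titanium surface turns each formyl group into a titanium-bound ketyl, the two ketyls join at C8 and C9 to give the titanium pinacolate 8, and C–O cleavage on the oxophilic metal at reflux releases the C8=C9 alkene and a titanium oxide. The closest known reaction type is the intramolecular titanium-mediated coupling of α,ω-dialdehydes to cycloalkenes, which is used for medium and large rings under slow addition. The 25-membered ring closes end to end by ketyl–ketyl coupling of the two chain termini held on the metal surface, so both formyl carbons become adjacent ring carbons and the new double bond is endocyclic. No stereocentre remains in 9: the two carbinol centres of 8 are transient and lost on deoxygenation, and the alkene geometry is irrelevant because step 4 saturates the bond. The step needs aldehyde–aldehyde over aldehyde–ester coupling, which rests on the much easier reduction of aldehydes than of an ester and on the fact that an ester–ketyl closure would have to form an eight-membered carbocycle (C1 to C8) or an 18-membered ring through the poorly electrophilic ester carbon; it also needs ring closure over oligomerisation, which the syringe-pump addition should secure by keeping the concentration of uncoupled dialdehyde very low.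

Step 4
Reactants: 9 (E)-tetracos-8-en-24-olide
Product: 10 24-tetracosanolide
Conditions: H2 (1 atm), 10% Pd/C, EtOAc, rt
Reagents that add atoms: none
Why: Heterogeneous catalytic hydrogenation: H2 adds across the isolated 1,2-disubstituted C8=C9 bond on the palladium surface, both alkene isomers give the same saturated lactone, and the ester is inert under these conditions; no stereocentre is formed.

Compound list
1 | 8-hydroxyoctanoic acid | OCCCCCCCC(=O)O | starting material
2 | 16-bromohexadecan-1-ol | OCCCCCCCCCCCCCCCCBr | starting material
3 | cesium 8-hydroxyoctanoate (formed in the flask, not isolated) | [Cs+].[O-]C(=O)CCCCCCCO | intermediate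
4 | 16-hydroxyhexadecyl 8-hydroxyoctanoate | OCCCCCCCC(=O)OCCCCCCCCCCCCCCCCO | intermediate
5 | 16-hydroxyhexadecyl 8-oxooctanoate (half-oxidised, not isolated) | O=CCCCCCCC(=O)OCCCCCCCCCCCCCCCCO | intermediate
6 | 16-oxohexadecyl 8-hydroxyoctanoate (half-oxidised, not isolated) | OCCCCCCCC(=O)OCCCCCCCCCCCCCCCC=O | intermediate
7 | 16-oxohexadecyl 8-oxooctanoate | O=CCCCCCCC(=O)OCCCCCCCCCCCCCCCC=O | intermediate
8 | titanium pinacolate of 8,9-dihydroxytetracosan-24-olide (titanium-bound 8,9-diolate, mixture of diastereomers, not isolated) | O=C1CCCCCCC2O[Ti]OC2CCCCCCCCCCCCCCCO1 | intermediate
9 | (E)-tetracos-8-en-24-olide, also named (E)-oxacyclopentacos-9-en-2-one | O=C1CCCCCC/C=C/CCCCCCCCCCCCCCCO1 | intermediate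
10 | 24-tetracosanolide (oxacyclopentacosan-2-one) | O=C1CCCCCCCCCCCCCCCCCCCCCCCO1 | target

Total step count: 4
Longest linear sequence: 4 steps (1 and 2 to 4, 7, 9 and 10)

Steps most likely to fail

1. Step 3 (titanium macrocyclisation). Intermolecular ketyl coupling may outrun ring closure and give dimers and oligomers. The coupling may also stall at the pinacol stage, or long exposure to low-valent titanium at reflux may attack the ester. Fallback, from 7 back to 9: dialdehyde 7 would be methylenated twice by Wittig reaction with methylenetriphenylphosphorane (Ph3PCH3Br, KN(SiMe3)2, THF, −78 to 0 °C) to give heptadec-16-en-1-yl non-8-enoate F1. Ring-closing olefin metathesis of the diene with the second-generation Grubbs catalyst RuCl2(=CHPh)(H2IMes)(PCy3) in dilute refluxing CH2Cl2 would expel ethene and join the same two carbons, C8 and C9. The route is rejoined at alkene 9, as an E/Z mixture that step 4 levels.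

2. Step 1 (carboxylate alkylation). Displacement by the sparingly soluble carboxylate may be slow, and ester exchange among the hydroxyl-bearing species may build oligoesters before the alkylation is complete. Fallback, from 1 back to 4, in which the ester is made by acylation of an alcohol instead of alkylation of a carboxylate: acid 1 would be silylated on both oxygens (tert-butyldimethylsilyl chloride, imidazole, DMF) to tert-butyldimethylsilyl 8-[(tert-butyldimethylsilyl)oxy]octanoate F2, which is not isolated. Its silyl ester would be cleaved selectively (K2CO3, MeOH/THF/H2O) to 8-[(tert-butyldimethylsilyl)oxy]octanoic acid F3. Steglich esterification (EDC·HCl, catalytic DMAP, CH2Cl2/THF) with an excess of commercial hexadecane-1,16-diol (OCCCCCCCCCCCCCCCCO) would give 16-hydroxyhexadecyl 8-[(tert-butyldimethylsilyl)oxy]octanoate F4. Removal of the silyl ether with HF·pyridine in THF would return to diol ester 4.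

3. Step 2 (double oxidation). The oxidation may stop partly at the hydroxy aldehyde stage, and the dialdehyde may be lost by hydration, self-condensation or aerial oxidation during removal of the iodine by-products. Fallback, from 2 back to 7, in which the acid-arm aldehyde comes from alkene cleavage under neutral conditions: bromo alcohol 2 would be alkylated with cesium non-8-enoate F5, made in the flask from commercial non-8-enoic acid (C=CCCCCCCC(=O)O) and Cs2CO3 in DMF, to give 16-hydroxyhexadecyl non-8-enoate F6. A single Dess–Martin oxidation would give the storable monoaldehyde 16-oxohexadecyl non-8-enoate F7. Ozonolysis (O3, CH2Cl2, −78 °C) would form the ozonide 16-oxohexadecyl 7-(1,2,4-trioxolan-3-yl)heptanoate F8, racemic at the trioxolane carbon, which PPh3 would reduce in the same flask to dialdehyde 7 directly before the cyclisation.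

Further compounds
F1 | step 3 | heptadec-16-en-1-yl non-8-enoate | C=CCCCCCCC(=O)OCCCCCCCCCCCCCCCC=C
F2 | step 1 | tert-butyldimethylsilyl 8-[(tert-butyldimethylsilyl)oxy]octanoate | CC(C)(C)[Si](C)(C)OCCCCCCCC(=O)O[Si](C)(C)C(C)(C)C
F3 | step 1 | 8-[(tert-butyldimethylsilyl)oxy]octanoic acid | CC(C)(C)[Si](C)(C)OCCCCCCCC(=O)O
F4 | step 1 | 16-hydroxyhexadecyl 8-[(tert-butyldimethylsilyl)oxy]octanoate | CC(C)(C)[Si](C)(C)OCCCCCCCC(=O)OCCCCCCCCCCCCCCCCO
F5 | step 2 | cesium non-8-enoate | [Cs+].[O-]C(=O)CCCCCCC=C
F6 | step 2 | 16-hydroxyhexadecyl non-8-enoate | C=CCCCCCCC(=O)OCCCCCCCCCCCCCCCCO
F7 | step 2 | 16-oxohexadecyl non-8-enoate | C=CCCCCCCC(=O)OCCCCCCCCCCCCCCCC=O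
F8 | step 2 | 16-oxohexadecyl 7-(1,2,4-trioxolan-3-yl)heptanoate | O=CCCCCCCCCCCCCCCCOC(=O)CCCCCCC1OCOO1
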